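**Retrosynthetic overview** (ring atoms are called O1–O2–C3–C4–C5–C6: C3 = O–CH, C4 = C(Me)–O(lactone), C5 = CH2, C6 = C(Me)(10-phenyldecyl)–O)

1. Target 17 ⇒ (lactone C4–O, C5–H) 3,6-dihydro-1,2-dioxin-3-ylacetic acid 15, by iodolactonization then deiodination; C3 dictates C4 because the γ-lactone can only be cis-fused.
2. 15 ⇒ (C4=C5) acyclic bis-allylic dialkyl peroxide 14, by ring-closing metathesis: the endoperoxide ring is closed by C–C and not by C–O bond formation, after the O–O bond and both O-bearing stereocentres are in place.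
3. 14 ⇒ (C3–O) tertiary hydroperoxide 7 + dienal 10, by amine-catalysed enantioselective β-peroxidation (sets C3); aldehyde oxidation, glycol cleavage and methylenation then give the acid arm and the C5 vinyl group.
4. 7 ⇒ (C6–O) Sharpless epoxide 6, by Mo-catalysed perhydrolysis with inversion (sets C6); 6 comes from (10-bromodecyl)benzene 1 via alkyne 2 and carboalumination.
5. Enabling feature: in the 1,2-dioxane ring the C4–C5 bond is flanked on both sides by the two peroxide-bearing carbons C3 and C6, and C4 carries the lactone oxygen γ to the acyl carbon. The fused γ-lactone is therefore the retron of a C4=C5 ring alkene with a C3 acetic acid arm, and that doubly allylic peroxide alkene is an RCM retron. Ring order: 1,2-dioxine (step 10), then γ-lactone (step 11).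

Key step: step 10

Assumption: in step 6 one pseudoenantiomer of the primary amine is taken to deliver the peroxy oxygen to the face of C3 that gives 3R; a model run with a simple tertiary hydroperoxide shows which one, and the route is written for it.

**Route**

Step 1
Reactants: 1 (10-bromodecyl)benzene
Product: 2 12-phenyldodec-1-yne
Conditions: LiC≡CH·H2NCH2CH2NH2, DMSO, 15 °C → rt
Reagents that add atoms: lithium acetylide ethylenediamine complex [Li+].[C-]#C.NCCN
Why: SN2 alkylation of an acetylide by a primary bromide; no stereocentre is involved.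

Step 2
Reactants: 2 12-phenyldodec-1-yne
Product: 5 (E)-3-methyl-13-phenyltridec-2-en-1-ol, via alkenyldimethylalane 3 (not isolated), via lithium alkenylaluminate 4 (not isolated)
Conditions: Me3Al, Cp2ZrCl2 (0.2 equiv), CH2Cl2, rt; n-BuLi, THF, −78 °C; (CH2O)n, −78 °C → rt; H2O
Reagents that add atoms: trimethylaluminium C[Al](C)C; paraformaldehyde (as formaldehyde) C=O
Why: Zr-catalysed syn-carboalumination of the terminal alkyne (Negishi carboalumination) places Me and Al cis, and hydroxymethylation of the aluminate proceeds with retention, which fixes the E alkene.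

Step 3
Reactants: 5 (E)-3-methyl-13-phenyltridec-2-en-1-ol
Product: 6 [(2S,3S)-3-methyl-3-(10-phenyldecyl)oxiran-2-yl]methanol
Conditions: Ti(OiPr)4 (5 mol %), L-(+)-diethyl tartrate (6 mol %), t-BuOOH, 4 Å MS, CH2Cl2, −20 °C
Reagents that add atoms: tert-butyl hydroperoxide CC(C)(C)OO
Why: Sharpless asymmetric epoxidation; the L-(+)-tartrate ligand directs oxygen to the alkene face that gives the (2S,3S)-epoxide, as with other E-3,3-disubstituted allylic alcohols.

Step 4
Reactants: 6 [(2S,3S)-3-methyl-3-(10-phenyldecyl)oxiran-2-yl]methanol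
Product: 7 (2S,3R)-3-hydroperoxy-3-methyl-13-phenyltridecane-1,2-diol
Conditions: anhydrous H2O2 in Et2O, H3PMo12O40 (cat.), rt
Reagents that add atoms: hydrogen peroxide OO
Why: Mo-catalysed perhydrolysis of an epoxide; H2O2 attacks the tertiary carbon anti to the epoxide oxygen, so the future C6 is set as R by inversion.

Step 5
Reactants: 8 (E)-2-methylbut-2-enal (tiglic aldehyde); 9 (triphenylphosphoranylidene)acetaldehyde
Product: 10 (2E,4E)-4-methylhexa-2,4-dienal
Conditions: toluene, 80 °C
Reagents that add atoms: none
Why: Wittig olefination with a stabilised formylmethylene ylide gives the E-configured two-carbon-homologated enal.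

Step 6
Reactants: 7 (2S,3R)-3-hydroperoxy-3-methyl-13-phenyltridecane-1,2-diol; 10 (2E,4E)-4-methylhexa-2,4-dienal (1.5 equiv)
Product: 11 (3R,4E)-3-{[(2S,3R)-1,2-dihydroxy-3-methyl-13-phenyltridecan-3-yl]peroxy}-4-methylhex-4-enal
Conditions: 9-amino-9-deoxy-epi-quinine or 9-amino-9-deoxy-epi-quinidine (10 mol %, pseudoenantiomer giving the drawn configuration at C3), CF3CO2H (20 mol %), toluene, 0 °C
Reagents that add atoms: none
Why: Iminium-catalysed enantioselective conjugate addition (oxa-Michael) of a tertiary hydroperoxide to an enal with a chiral primary amine salt; the catalyst shields one face of C3 of the iminium ion, so C3 is set as R under reagent control, remote from C6, and the hindered tertiary alkoxide is a poor leaving group, which disfavours collapse to the epoxide.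

Step 7
Reactants: 11 (3R,4E)-3-{[(2S,3R)-1,2-dihydroxy-3-methyl-13-phenyltridecan-3-yl]peroxy}-4-methylhex-4-enal
Product: 12 (3R,4E)-3-{[(2S,3R)-1,2-dihydroxy-3-methyl-13-phenyltridecan-3-yl]peroxy}-4-methylhex-4-enoic acid
Conditions: NaClO2, NaH2PO4, 2-methyl-2-butene, t-BuOH/H2O, 0 °C
Reagents that add atoms: sodium chlorite [Na+].[O-]Cl=O
Why: Pinnick oxidation converts the aldehyde to the acid under buffered conditions that should leave the dialkyl peroxide, the diol and the alkene (HOCl scavenged) untouched.

Step 8
Reactants: 12 (3R,4E)-3-{[(2S,3R)-1,2-dihydroxy-3-methyl-13-phenyltridecan-3-yl]peroxy}-4-methylhex-4-enoic acid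
Product: 13 (3R,4E)-4-methyl-3-{[(2R)-2-methyl-1-oxo-12-phenyldodecan-2-yl]peroxy}hex-4-enoic acid
Conditions: NaIO4, THF/H2O (pH 7), 0 °C
Reagents that add atoms: none
Why: Periodate glycol cleavage (Malaprade reaction) removes the terminal CH2OH carbon and unmasks C5 as a non-enolisable α-peroxy aldehyde without touching the O–O bond.

Step 9
Reactants: 13 (3R,4E)-4-methyl-3-{[(2R)-2-methyl-1-oxo-12-phenyldodecan-2-yl]peroxy}hex-4-enoic acid
Product: 14 (3R,4E)-4-methyl-3-{[(3R)-3-methyl-13-phenyltridec-1-en-3-yl]peroxy}hex-4-enoic acid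
Conditions: Ph3PCH3Br, KN(SiMe3)2 (3 equiv of ylide), THF, −78 → 0 °C; aq. NaH2PO4
Reagents that add atoms: methyltriphenylphosphonium bromide C[P+](c1ccccc1)(c1ccccc1)c1ccccc1.[Br-]
Why: Wittig methylenation of the non-enolisable aldehyde installs the C5 vinyl group; the acid is carried as its carboxylate, which should not undergo E1cB loss of the peroxide.

Step 10
Reactants: 14 (3R,4E)-4-methyl-3-{[(3R)-3-methyl-13-phenyltridec-1-en-3-yl]peroxy}hex-4-enoic acid
Product: 15 2-[(3R,6R)-4,6-dimethyl-6-(10-phenyldecyl)-3,6-dihydro-1,2-dioxin-3-yl]acetic acid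
Conditions: second-generation Hoveyda–Grubbs catalyst RuCl2(H2IMes)(=CH-C6H4-2-OiPr) (5 mol %), CH2Cl2 (0.002 M), 40 °C
Reagents that add atoms: none
Why: Ring-closing olefin metathesis: the Ru alkylidene loads on the monosubstituted C5 vinyl group, adds across the tethered trisubstituted C4 alkene to a ruthenacyclobutane and cycloreverts to the C4=C5 ring alkene, expelling propene. The closest known reaction type is RCM in which a vinyl group on a quaternary, oxygen-bearing allylic carbon closes onto a trisubstituted alkene, together with olefin metathesis on alkenes that carry a dialkyl peroxide. One ring is closed, the six-membered 3,6-dihydro-1,2-dioxine O1–O2–C3–C4=C5–C6, by C=C formation between C4 and C5 (metathesis closure of a 1,7-diene through the O–O tether, helped by the quaternary C6). No stereocentre is formed; C3 and C6 should pass through unchanged because the conditions are neutral and non-nucleophilic. The step needs carbene chemistry to outrun O–O reduction and ring closure to outrun oligomerisation, which the phosphine-free catalyst, high dilution and the two hindered, non-dimerising alkenes should secure, with loss of volatile propene as driving force.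

Step 11
Reactants: 15 2-[(3R,6R)-4,6-dimethyl-6-(10-phenyldecyl)-3,6-dihydro-1,2-dioxin-3-yl]acetic acid
Product: 16 (3R,4R,4aS,7aR)-4-iodo-3,4a-dimethyl-3-(10-phenyldecyl)tetrahydrofuro[3,2-c][1,2]dioxin-6(3H)-one (iodine on C5, trans to the lactone oxygen)
Conditions: I2, NaHCO3, MeCN/H2O, 0 °C, dark
Reagents that add atoms: iodine II
Why: Iodolactonization: the carboxylate attacks the iodonium ion at the more substituted C4 in a 5-exo mode, and since a γ-lactone can only be cis-fused to the six-membered ring, C3 dictates C4, with iodine anti on C5.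

Step 12
Reactants: 16 (3R,4R,4aS,7aR)-4-iodo-3,4a-dimethyl-3-(10-phenyldecyl)tetrahydrofuro[3,2-c][1,2]dioxin-6(3H)-one
Product: 17 (3R,4aR,7aR)-3,4a-dimethyl-3-(10-phenyldecyl)tetrahydrofuro[3,2-c][1,2]dioxin-6(3H)-one (target)
Conditions: n-Bu3SnH, Et3B (cat.), air, toluene, 0 °C → rt
Reagents that add atoms: none
Why: Radical dehalogenation with a tin hydride; the secondary C5 radical is endocyclic and cannot reach the collinear geometry for attack on the ring O–O bond, and it should be reduced faster than stannyl radicals attack a dialkyl peroxide, so no stereocentre changes.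

**Compound list**

1 | (10-bromodecyl)benzene | BrCCCCCCCCCCc1ccccc1 | starting material
2 | 12-phenyldodec-1-yne | C#CCCCCCCCCCCc1ccccc1 | intermediate
3 | (E)-dimethyl(2-methyl-12-phenyldodec-1-en-1-yl)alane | C[Al](C)/C=C(\C)CCCCCCCCCCc1ccccc1 | intermediate
4 | lithium (E)-butyl(dimethyl)(2-methyl-12-phenyldodec-1-en-1-yl)aluminate | [Li+].CCCC[Al-](C)(C)/C=C(\C)CCCCCCCCCCc1ccccc1 | intermediate
5 | (E)-3-methyl-13-phenyltridec-2-en-1-ol | OC/C=C(\C)CCCCCCCCCCc1ccccc1 | intermediate
6 | [(2S,3S)-3-methyl-3-(10-phenyldecyl)oxiran-2-yl]methanol | OC[C@@H]1O[C@@]1(C)CCCCCCCCCCc1ccccc1 | intermediate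
7 | (2S,3R)-3-hydroperoxy-3-methyl-13-phenyltridecane-1,2-diol | OC[C@H](O)[C@](C)(OO)CCCCCCCCCCc1ccccc1 | intermediate
8 | (E)-2-methylbut-2-enal (tiglic aldehyde) | C/C=C(\C)C=O | starting material
9 | (triphenylphosphoranylidene)acetaldehyde | O=CC=P(c1ccccc1)(c1ccccc1)c1ccccc1 | starting material
10 | (2E,4E)-4-methylhexa-2,4-dienal | C/C=C(\C)/C=C/C=O | intermediate
11 | (3R,4E)-3-{[(2S,3R)-1,2-dihydroxy-3-methyl-13-phenyltridecan-3-yl]peroxy}-4-methylhex-4-enal | O=CC[C@@H](OO[C@](C)(CCCCCCCCCCc1ccccc1)[C@@H](O)CO)/C(C)=C/C | intermediate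
12 | (3R,4E)-3-{[(2S,3R)-1,2-dihydroxy-3-methyl-13-phenyltridecan-3-yl]peroxy}-4-methylhex-4-enoic acid | OC(=O)C[C@@H](OO[C@](C)(CCCCCCCCCCc1ccccc1)[C@@H](O)CO)/C(C)=C/C | intermediate
13 | (3R,4E)-4-methyl-3-{[(2R)-2-methyl-1-oxo-12-phenyldodecan-2-yl]peroxy}hex-4-enoic acid | OC(=O)C[C@@H](OO[C@](C)(CCCCCCCCCCc1ccccc1)C=O)/C(C)=C/C | intermediate
14 | (3R,4E)-4-methyl-3-{[(3R)-3-methyl-13-phenyltridec-1-en-3-yl]peroxy}hex-4-enoic acid | OC(=O)C[C@@H](OO[C@](C)(CCCCCCCCCCc1ccccc1)C=C)/C(C)=C/C | intermediate
15 | 2-[(3R,6R)-4,6-dimethyl-6-(10-phenyldecyl)-3,6-dihydro-1,2-dioxin-3-yl]acetic acid | OC(=O)C[C@H]1OO[C@](C)(CCCCCCCCCCc2ccccc2)C=C1C | intermediate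
16 | (3R,4R,4aS,7aR)-4-iodo-3,4a-dimethyl-3-(10-phenyldecyl)tetrahydrofuro[3,2-c][1,2]dioxin-6(3H)-one | C[C@@]1(CCCCCCCCCCc2ccccc2)[C@H](I)[C@@]2(C)OC(=O)C[C@H]2OO1 | intermediate
17 | (3R,4aR,7aR)-3,4a-dimethyl-3-(10-phenyldecyl)tetrahydrofuro[3,2-c][1,2]dioxin-6(3H)-one | C[C@@]1(CCCCCCCCCCc2ccccc2)C[C@@]2(C)OC(=O)C[C@H]2OO1 | target

**Totals and risks**

Total step count: 12. Longest linear sequence: 11 steps (steps 1–4 and 6–12).

The three steps most likely to fail:

Step 6. The β-hydroxy hydroperoxide may condense with the aldehyde carbonyl to a cyclic peroxyacetal instead of adding in conjugate fashion. The β-peroxy enamine may collapse to the epoxide by oxygen transfer. Addition may occur at the far end of the diene. Reversibility of the addition may erode selectivity at C3. Fallback (the roles of the fragments are reversed; it sets out from 10 and 6 and returns at 12): dienal 10 is peroxidised under the same amine catalysis (the appropriate pseudoenantiomer) with the simple tertiary hydroperoxide 2-methoxypropan-2-yl hydroperoxide to give (3R,4E)-3-[(2-methoxypropan-2-yl)peroxy]-4-methylhex-4-enal F1. Chlorite oxidation gives (3R,4E)-3-[(2-methoxypropan-2-yl)peroxy]-4-methylhex-4-enoic acid F2, and aqueous acetic acid removes the peroxyketal to give (3R,4E)-3-hydroperoxy-4-methylhex-4-enoic acid F3. This secondary hydroperoxide then opens epoxy alcohol 6 at the tertiary carbon with inversion (H3PMo12O40 or Yb(OTf)3 catalysis) and should give 12 directly. The tertiary C–O bond is thus formed in the union, and no β-hydroxy hydroperoxide ever meets an aldehyde.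

Step 10. Carbene loading on the neopentyl-type vinyl group may be slow, the ruthenium centre may cleave the O–O bond, the carboxylate may bind the catalyst, or the alkenes may isomerise. Fallback (relay ring closure; it sets out from 13 and returns at 15): aldehyde 13 is olefinated with the ylide from (hex-5-en-1-yl)triphenylphosphonium bromide to give (3R,4E)-4-methyl-3-{[(6Z,8R)-8-methyl-18-phenyloctadeca-1,6-dien-8-yl]peroxy}hex-4-enoic acid F4. The catalyst then initiates at the unhindered terminal alkene, expels cyclopentene and so delivers the carbene directly onto C5, which should close onto C4 to give 15.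

Step 12. Stannyl radicals may attack the O–O bond, or the C5 radical may displace at peroxide oxygen to give an oxirane. Fallback (no halogen and no tin; it sets out from 15 and returns at 17): direct Markovnikov hydro-lactonization of 15 by hydrogen-atom transfer, with Co(salen) (C16H14CoN2O2, cat.), N-fluoro-2,4,6-trimethylpyridinium tetrafluoroborate and PhSiH3. The tertiary C4 radical is oxidised to the cation and captured by the acid arm on the only face that allows cis fusion. This detour creates no new compound (F0).

Further compounds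
F1 | step 6 | (3R,4E)-3-[(2-methoxypropan-2-yl)peroxy]-4-methylhex-4-enal | O=CC[C@@H](OOC(C)(C)OC)/C(C)=C/C
F2 | step 6 | (3R,4E)-3-[(2-methoxypropan-2-yl)peroxy]-4-methylhex-4-enoic acid | OC(=O)C[C@@H](OOC(C)(C)OC)/C(C)=C/C
F3 | step 6 | (3R,4E)-3-hydroperoxy-4-methylhex-4-enoic acid | OC(=O)C[C@@H](OO)/C(C)=C/C
F4 | step 10 | (3R,4E)-4-methyl-3-{[(6Z,8R)-8-methyl-18-phenyloctadeca-1,6-dien-8-yl]peroxy}hex-4-enoic acid | OC(=O)C[C@@H](OO[C@](C)(CCCCCCCCCCc1ccccc1)/C=C\CCCC=C)/C(C)=C/C
F0 | step 12 | none | none
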